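The bis adduct grows out of the substrate in two additions, each taking one reagent, so the first thing to ask of any flask is how far its substrate has gone.

| flask | substrate | reagent | scavenger | temperature | remark | time |
|---|---|---|---|---|---|---|
| Tuesday's | 0.16 M | 0.288 M | 0.192 M | 85 °C | run made earlier |  |
| Sunday's | 0.16 M | 0.40 M | 0.192 M | 96 °C | run made earlier |  |
| Wednesday's | 0.16 M | 0.63 M | 0.192 M | 85 °C | run made earlier |  |
| Friday's | 0.16 M | 0.288 M | 0.096 M | 96 °C | run made earlier |  |
| grey | 0.16 M | 0.288 M | 0.192 M | 90 °C | everything together at the start | 6.0 h |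
| blue | 0.16 M | 0.288 M | 0.192 M |  | everything together at the start at 60 °C, warmed to 90 °C at 5.0 h | 6.0 h |
| ochre | 0.16 M | 0.288 M (fed, over 5.0 h) | 0.192 M | 90 °C | all else is in the flask from the start; the feed brings no volume worth counting | 6.0 h |
| amber | 0.16 M (fed, over 5.0 h) | 0.288 M | 0.192 M |  | the addition at 60 °C, then warmed to 90 °C; the feed brings no volume worth counting | 6.0 h |
| violet | 0.16 M (fed, over 5.0 h) | 0.288 M | 0.192 M | 90 °C | all else is in the flask from the start; the feed brings no volume worth counting | 6.0 h |

| run | time / h | bis adduct / % | single product / % |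
|---|---|---|---|
| Tuesday's | 0.417 | 0.7 | 7.5 |
| Tuesday's | 1.33 | 4.6 | 18.5 |
| Tuesday's | 2.00 | 9.3 | 21.2 |
| Tuesday's | 3.00 | 14.2 | 25.2 |
| Tuesday's | 5.00 | 24.6 | 25.6 |
| Tuesday's | 6.00 | 28.2 | 26.4 |
| Sunday's | 0.417 | 2.8 | 15.1 |
| Sunday's | 1.33 | 20.1 | 23.5 |
| Sunday's | 2.00 | 29.1 | 22.3 |
| Sunday's | 3.00 | 38.8 | 21.5 |
| Sunday's | 5.00 | 51.3 | 19.4 |
| Sunday's | 6.00 | 54.3 | 17.3 |
| Wednesday's | 1.00 | 10.5 | 23.2 |
| Wednesday's | 2.00 | 25.5 | 25.7 |
| Wednesday's | 3.00 | 37.7 | 24.6 |
| Wednesday's | 4.00 | 48.3 | 22.0 |
| Wednesday's | 5.00 | 54.3 | 19.6 |
| Wednesday's | 6.00 | 59.1 | 17.7 |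
| Friday's | 0.500 | 3.3 | 13.7 |
| Friday's | 1.50 | 14.8 | 21.4 |
| Friday's | 3.00 | 28.4 | 23.2 |
| Friday's | 4.00 | 34.1 | 22.8 |
| Friday's | 6.00 | 42.0 | 20.9 |

(standard deviation of a reading: 0.5 percentage points)

- for released group the idle adduct is counted in
- what may be going on: 2 reagent -> homo dimer; released group -> by-product carried off; reagent + bis adduct -> triple product + released group; scavenger + released group -> scavenged by-product; reagent + single product -> bis adduct + released group; substrate + reagent -> single product + released group; reagent + released group <-> idle adduct

- the flask that comes out highest in amount of bis adduct, in percent of the substrate charged; "all alike" if 1.5 percentage points covers them all (grey / blue / ochre / amber / violet / all alike)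
- amount of bis adduct at the end, in percent of the substrate charged, grey
- amount of bis adduct at the end, in percent of the substrate charged, blue
- amount of bis adduct at the end, in percent of the substrate charged, ochre
- amount of bis adduct at the end, in percent of the substrate charged, amber
- amount of bis adduct at the end, in percent of the substrate charged, violet

Call the depth of a flask the logarithm of substrate charged over substrate left. In the readings, substrate left is what single product and bis adduct leave of the charge, with triple product counted as nothing. If both additions go first order in reagent, then at one temperature, with the substrate in from the start, bis adduct follows depth along one curve, set by the selectivity factor, whatever course the reagent took. You can see this in the readings: Tuesday's run at 5.00 h and Wednesday's at 2.00 h stand at depths 0.697 and 0.717, with bis adduct at 24.6% and 25.5%.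

Now ask which settings move the depth at 6.00 h. Take reagent first. From Tuesday's run to Wednesday's, with temperature and scavenger held, the depth goes from 0.790 to 1.46, so

  order in reagent = ln(depth ratio) / ln(charge ratio) = 0.786

and the reagent charge must be known well. Sunday's run against Friday's gives 0.726, although Friday's flask holds half the scavenger. The two orders are about equal, so the scavenger can be known loosely. Going from 85 °C to 96 °C, Tuesday's run to Friday's, with the scavenger changed as well, raises the depth by a factor of 1.26 and the bis adduct reading from 28.2% to 42.0%, so the temperature has to be known well too.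

Grey has the reagent charge of those two runs, so I interpolate between them:

  depth, grey = 0.876

  bis adduct, grey = 34.1%

This depth of grey is the number to carry. I take grey as the flask to beat: ochre, amber and violet have a charge fed in over 5.0 h, and blue stands at 60 °C until then.

The forecast, with the words “Grey has the most exposure”, names grey: grey 34%, blue 12.5%, ochre 22%, amber 8%, violet 20%.

The simulation gives grey highest: grey 35.2%, blue 11.5%, ochre 24.7%, amber 8.31%, violet 18.7%.

    2 reagent → homo dimer (k = 6.50 × 10⁻⁵ /M/s, Ea = 88.0 kJ/mol)
    released group → by-product carried off (k = 0.00140 /s, Ea = 119 kJ/mol)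
    reagent + bis adduct → triple product + released group (k = 8.50 × 10⁻⁶ /M/s, Ea = 106 kJ/mol)
    scavenger + released group → scavenged by-product (k = 0.0620 /M/s, Ea = 64.0 kJ/mol)
    reagent + single product → bis adduct + released group (k = 6.00 × 10⁻⁴ /M/s, Ea = 80.0 kJ/mol)
    substrate + reagent → single product + released group (k = 2.90 × 10⁻⁴ /M/s, Ea = 63.0 kJ/mol)
    reagent + released group ⇌ idle adduct, settled at all times (K = 1.10 /M, ΔH = −40.0 kJ/mol)
    (constants at 90 °C)

Grey ends with 41% of its substrate left, a depth of 0.892 against the 0.876 reckoned from Tuesday's and Friday's runs. Ochre, with its reagent fed over 5.0 h, stands shallower than grey, at 0.681, and Tuesday's run stood at 0.697 at 5.00 h. There Tuesday's bis adduct read 24.6%, and ochre's ends at 24.7%.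

(All runs are calculated on assumed constants; scatter was added.)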